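## Analysis of the target

The target 16 is a diaryl ether. Ring A is a benzoic acid with CO2H on C1, OMe on C2, the (1R)-1-hydroxy-3-methylbutyl chain on C3, hydrogen on C4 and C5, and the ether oxygen on C6. Ring B is bound through C1' and carries OH on C2', CH3 on C4' and CH2OH on C6'.

Ring A is 1,2,3,4-tetrasubstituted with four different groups in a row. The ether bond C6–O–C1' is flanked by three ortho substituents (CO2H on ring A, OH and CH2OH on ring B), which makes it the hardest bond to form between two separate arenes.

The only stereocentre is the benzylic carbinol (R). It sits ortho to OMe and para to the ether oxygen, so it ionizes easily under acid and is prone to benzylic oxidation. It is best set late.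

Three hydroxyl groups and a carboxylic acid must end up free. The ring B phenol is oxidizable, and the acid can close a seven-membered lactone onto O–C2' on dehydration.

The feature that invites the strategy is the pair of 1,2-relationships across the ether: CO2H on C1 next to the oxygen on C6 of ring A, and OH on C2' next to the ether carbon C1' of ring B. This is the pattern left when a 2,2'-dihydroxybenzophenone, whose carbonyl carbon joins C1 and C1', is spirocyclized oxidatively (O on C6 to C1') and the bond between the carbonyl carbon and C1' is then cleaved. The carboxyl carbon and the CH2OH carbon on C6' are then the two carbons of a phthalide.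

## Retrosynthetic reasoning

**16 to 15.** The C–H bond of the carbinol is cut last, so 16 comes from aryl ketone 15 by an enantioselective hydride transfer. The stereocentre then never meets acid, base or oxidant. The ketone is also needed earlier, because it deactivates ring A in the key step.

**15 to 13 (key disconnection).** The ether bond C6–O–C1' is opened and the carboxyl carbon is reconnected to C1'. The diaryl ether acid 15 thus becomes benzophenone 13, with spirodienone 14 between them. In the forward direction the phenolic oxygen on C6 attacks C1' of the oxidized ring B in a five-membered closure. Base then cleaves the bond between the former carbonyl carbon and the spiro carbon. One operation builds the hindered ether intramolecularly, releases the carboxylic acid on C1 and returns the phenol on C2'. The precursor 13 falls apart at an aryl–carbonyl bond into two simple arenes.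

**13 to 12 to 11.** Only functional group changes are made here. The two phenols of 13 are masked as acetals in 12 (both acetals serve as directing groups earlier). The side-chain ketone of 12 comes from the carbinol of 11, which is the form that survives organolithium chemistry.

**11 to 3 and 9.** The bond between C1 of ring A and the future carboxyl carbon is cut. Ring A acts as the aryllithium 10, made from 3 by lithiation between its two oxygen substituents. Ring B is phthalide 9, which delivers ring B, the carboxyl carbon and the CH2OH group at the right oxidation levels in one piece.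

**9 to 6 to 5 to 4.** The lactone carbonyl of 9 is removed from the position between the acetal oxygen and the CH2OH group. This leads to benzylic alcohol 6, by way of the dilithio species 7 and hydroxy acid 8, and from there to the commercial ester 4 via 5.

**3 to 2 to 1.** The isobutyl–carbinol bond is cut, which leads to aldehyde 2 and the commercial phenol 1. Compound 1 already has OMe and OH in the required 1,3-relationship, with the carbonyl ortho to OMe.

## Alternatives that were turned down

**Alternative 1:** (textbook) Cut the ether bond C6–O–C1' between two separate arenes. The forward step is a nucleophilic aromatic substitution (or Ullmann coupling) of the 2,6-disubstituted phenol A1 with fluoro aldehyde A2 to give diaryl ether A3, followed by oxidation of the aldehyde and introduction of the side chain. It was turned down for three reasons. The ether would be formed between a doubly ortho-substituted phenoxide and an ortho-substituted electrophile, which is the slowest possible case. The side chain would have to enter A3 at C3, whereas electrophiles prefer C5 (para to OMe) or ring B. Carrying the chain in from the start would need a separately built 1,2,3,4-tetrasubstituted fluoroarene and still three phenol protections. It is also the route most chemists would draw first.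

**Alternative 2:** Cut both the ether bond and the C1–CO2H bond. The forward step is a three-component coupling in which the phenoxide of A1 adds to the 3-methoxybenzyne released from A4 (meta to OMe, as the methoxy group dictates), and the aryl anion ortho to OMe is carboxylated to give acid A5. It was turned down because a phenoxide in this carboxylative aryne coupling has no close precedent: the phenol protonates the aryl anion and the phenoxide is reversibly carbonated. The C3 side chain is also still missing, with the same regiochemical problem as in A3, unless a far more elaborate aryne precursor is made.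

**Alternative 3:** Build ring A from open-chain pieces by a Danheiser benzannulation. Photochemical Wolff rearrangement of diazo ketone A6 gives a vinylketene, which combines with aryl ynol ether A7 to give phenol A8 with the ester, the ether oxygen and the side chain already in place. It was turned down for three reasons. A7 is an acceptor-substituted ynol ether of a hindered phenol and an untested, electron-poor ketenophile. The hard ether bond is only moved into the preparation of A7. A6 and A7 each need several steps, so the precursor is not simpler than the product.

Key step: step 9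

Remark: 1 and 4 are taken as commercial. Compounds 11, 12 and 13 are hydroxy ketone/cyclic hemiketal tautomers drawn in the form expected to dominate; the carbinol centre of 3 and 11 and the hemiketal centre of 11 and 12 are uncontrolled and are erased before step 10.

## Route

Step 1
Reactants: 1 4-hydroxy-2-methoxybenzaldehyde
Product: 2 2-methoxy-4-(methoxymethoxy)benzaldehyde
Conditions: MOMCl, i-Pr2NEt, CH2Cl2, 0 °C → rt
Reagents that add atoms: chloromethyl methyl ether COCCl
Why: Williamson-type O-alkylation of the phenol; the acetal is the ortho-directing group for step 6 and is removed by the single acid treatment of step 8.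

Step 2
Reactants: 2 2-methoxy-4-(methoxymethoxy)benzaldehyde
Product: 3 1-[2-methoxy-4-(methoxymethoxy)phenyl]-3-methylbutan-1-ol (racemic)
Conditions: i-BuMgBr, THF, 0 °C; then H2O
Reagents that add atoms: isobutylmagnesium bromide CC(C)C[Mg]Br
Why: Grignard addition to the aldehyde; the carbinol is racemic on purpose, since it only masks the later ketone as a lithium alkoxide during step 6.

Step 3
Reactants: 4 methyl 3-hydroxy-5-methylbenzoate
Product: 5 methyl 3-(methoxymethoxy)-5-methylbenzoate
Conditions: MOMCl, i-Pr2NEt, CH2Cl2, 0 °C → rt
Reagents that add atoms: chloromethyl methyl ether COCCl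
Why: Williamson-type O-alkylation; the acetal oxygen will direct the lithiation of step 5.

Step 4
Reactants: 5 methyl 3-(methoxymethoxy)-5-methylbenzoate
Product: 6 [3-(methoxymethoxy)-5-methylphenyl]methanol
Conditions: LiAlH4, THF, 0 °C; then H2O, aq NaOH
Reagents that add atoms: none
Why: Hydride reduction of the ester to the benzylic alcohol; the acetal is inert to hydride.

Step 5
Reactants: 6 [3-(methoxymethoxy)-5-methylphenyl]methanol
Product: 9 7-(methoxymethoxy)-5-methyl-2-benzofuran-1(3H)-one, via dilithio species 7 (not isolated), via hydroxy acid 8 (not isolated)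
Conditions: n-BuLi (2.3 equiv), TMEDA, Et2O, 0 °C → rt; CO2, −78 °C; then 1 M HCl to pH 3, rt
Reagents that add atoms: carbon dioxide O=C=O
Why: Directed ortho-metalation in which the lithium alkoxide and the acetal oxygen cooperate, so the position between them is lithiated, as known for 3-alkoxybenzyl alcohols; carboxylation and lactonization on mild acidification should give the phthalide with the acetal intact.

Step 6
Reactants: 3 1-[2-methoxy-4-(methoxymethoxy)phenyl]-3-methylbutan-1-ol (racemic); 9 7-(methoxymethoxy)-5-methyl-2-benzofuran-1(3H)-one
Product: 11 1-[3-(1-hydroxy-3-methylbutyl)-2-methoxy-6-(methoxymethoxy)phenyl]-7-(methoxymethoxy)-5-methyl-1,3-dihydro-2-benzofuran-1-ol (mixture of stereoisomers), via aryllithium alkoxide 10 (not isolated)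
Conditions: 3, n-BuLi (2.2 equiv), THF, 0 °C; then 9, −78 → 0 °C; then H2O
Reagents that add atoms: none
Why: After O-deprotonation, directed ortho-metalation takes place at the ring C–H between OMe and the acetal oxygen, the most acidic site; the aryllithium adds to the lactone carbonyl and the adduct should persist as a lithium hemiketal alkoxide, which prevents a second addition. The two new centres are uncontrolled and are erased in steps 7 to 9.

Step 7
Reactants: 11 1-[3-(1-hydroxy-3-methylbutyl)-2-methoxy-6-(methoxymethoxy)phenyl]-7-(methoxymethoxy)-5-methyl-1,3-dihydro-2-benzofuran-1-ol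
Product: 12 1-{3-[1-hydroxy-7-(methoxymethoxy)-5-methyl-1,3-dihydro-2-benzofuran-1-yl]-2-methoxy-4-(methoxymethoxy)phenyl}-3-methylbutan-1-one (racemic at the hemiketal carbon)
Conditions: DDQ (1.2 equiv), CH2Cl2, rt
Reagents that add atoms: none
Why: DDQ dehydrogenation of an electron-rich benzylic alcohol, in which hydride abstraction is assisted by the para acetal oxygen and the ortho OMe of ring A; the hemiketal carbon has no hydrogen and the benzylic CH2 of ring B is meta to its oxygen and not activated.

Step 8
Reactants: 12 1-{3-[1-hydroxy-7-(methoxymethoxy)-5-methyl-1,3-dihydro-2-benzofuran-1-yl]-2-methoxy-4-(methoxymethoxy)phenyl}-3-methylbutan-1-one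
Product: 13 1-{4-hydroxy-3-[2-hydroxy-6-(hydroxymethyl)-4-methylbenzoyl]-2-methoxyphenyl}-3-methylbutan-1-one
Conditions: 3 M HCl, THF/H2O, 45 °C
Reagents that add atoms: none
Why: Acid hydrolysis of both aryl methoxymethyl acetals; the two freed phenols hydrogen-bond to the ketone and should draw the hemiketal equilibrium to the open 2,2'-dihydroxybenzophenone, while water as cosolvent suppresses ketal and isobenzofuran formation. No stereocentre is present, so acid is harmless here.

Step 9
Reactants: 13 1-{4-hydroxy-3-[2-hydroxy-6-(hydroxymethyl)-4-methylbenzoyl]-2-methoxyphenyl}-3-methylbutan-1-one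
Product: 15 6-[2-hydroxy-6-(hydroxymethyl)-4-methylphenoxy]-2-methoxy-3-(3-methylbutanoyl)benzoic acid, via spirodienone 14 (not isolated)
Conditions: PhI(OAc)2 (1.05 equiv), (CF3)2CHOH, 0 °C; then aq KOH, THF, 0 °C → rt; then 1 M HCl to pH 3
Reagents that add atoms: potassium hydroxide [K+].[OH-]
Why: The trivalent iodine reagent exchanges an acetate for the ring B phenol, and the phenolic oxygen on C6 of ring A then attacks C1' of ring B with loss of PhI and acetate, a 5-exo-trig closure that forms the benzofuran-3(2H)-one ring and dearomatizes ring B to the 6,6-disubstituted cyclohexa-2,4-dienone 14. The closest known reaction type is the oxidative cyclization of 2,2'-dihydroxybenzophenones to grisa-3',5'-diene-2',3-diones and their cleavage or ring expansion to diphenyl ether acids and depsidones, the path by which such diphenyl ethers arise in nature. In 14 the bond between C3 and the spiro carbon is that of a C-acylated phenol, so hydroxide adds to the C3 carbonyl and the bond breaks in a retro-Claisen step driven by rearomatization of ring B; this gives the carboxylate on C1, the ether oxygen on C1' and the phenoxide on C2' in one event. The spiro carbon is the only new stereocentre; it forms without control and is destroyed in the cleavage. Three selectivities are needed. Ring B and not ring A must be dearomatized, which the ortho aroyl and para 3-methylbutanoyl groups on the ring A phenol should secure, since they leave ring B as the only oxidizable phenol. Attack must occur at C1' and not at the open para position C5', which is secured because only C1' is within reach of the tethered oxygen and the solvent is non-nucleophilic. Cleavage must occur at C3 and not at the dienone carbonyl, which the gain of aromaticity on departure of ring B as a phenoxide should secure. Participation of the neighbouring hydroxymethyl group or a 1,3-acyl shift in 14 would not be harmful, since the same hydroxide treatment converges on 15.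

Step 10
Reactants: 15 6-[2-hydroxy-6-(hydroxymethyl)-4-methylphenoxy]-2-methoxy-3-(3-methylbutanoyl)benzoic acid
Product: 16 6-[2-hydroxy-6-(hydroxymethyl)-4-methylphenoxy]-3-[(1R)-1-hydroxy-3-methylbutyl]-2-methoxybenzoic acid
Conditions: RuCl[(R,R)-TsDPEN](p-cymene) (2 mol %), HCO2Na, H2O/MeOH, 40 °C; then pH 4
Reagents that add atoms: none
Why: Noyori–Ikariya asymmetric transfer hydrogenation of an aryl alkyl ketone; with the (R,R) ligand the divalent ruthenium hydride should deliver hydride to the Si face through the six-membered transition state organized by the CH/π contact between the η6-arene and ring A, which gives the (R)-carbinol. The substrate dissolves as its sodium carboxylate, no group needs protection, and the new stereocentre meets no further reagent.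

## Compound list

1 | 4-hydroxy-2-methoxybenzaldehyde | COc1cc(O)ccc1C=O | starting material
2 | 2-methoxy-4-(methoxymethoxy)benzaldehyde | COCOc1ccc(C=O)c(OC)c1 | intermediate
3 | 1-[2-methoxy-4-(methoxymethoxy)phenyl]-3-methylbutan-1-ol (racemic) | COCOc1ccc(C(O)CC(C)C)c(OC)c1 | intermediate
4 | methyl 3-hydroxy-5-methylbenzoate | COC(=O)c1cc(C)cc(O)c1 | starting material
5 | methyl 3-(methoxymethoxy)-5-methylbenzoate | COCOc1cc(C)cc(C(=O)OC)c1 | intermediate
6 | [3-(methoxymethoxy)-5-methylphenyl]methanol | COCOc1cc(C)cc(CO)c1 | intermediate
7 | lithium [2-lithio-3-(methoxymethoxy)-5-methylphenyl]methanolate (dilithio species, not isolated) | COCOc1cc(C)cc(CO[Li])c1[Li] | intermediate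
8 | 2-(hydroxymethyl)-6-(methoxymethoxy)-4-methylbenzoic acid (hydroxy acid, not isolated) | COCOc1cc(C)cc(CO)c1C(=O)O | intermediate
9 | 7-(methoxymethoxy)-5-methyl-2-benzofuran-1(3H)-one | COCOc1cc(C)cc2COC(=O)c12 | intermediate
10 | lithium 1-[3-lithio-2-methoxy-4-(methoxymethoxy)phenyl]-3-methylbutan-1-olate (aryllithium alkoxide, not isolated) | COCOc1ccc(C(O[Li])CC(C)C)c(OC)c1[Li] | intermediate
11 | 1-[3-(1-hydroxy-3-methylbutyl)-2-methoxy-6-(methoxymethoxy)phenyl]-7-(methoxymethoxy)-5-methyl-1,3-dihydro-2-benzofuran-1-ol (mixture of stereoisomers) | COCOc1ccc(C(O)CC(C)C)c(OC)c1C1(O)OCc2cc(C)cc(OCOC)c12 | intermediate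
12 | 1-{3-[1-hydroxy-7-(methoxymethoxy)-5-methyl-1,3-dihydro-2-benzofuran-1-yl]-2-methoxy-4-(methoxymethoxy)phenyl}-3-methylbutan-1-one (racemic at the hemiketal carbon) | COCOc1ccc(C(=O)CC(C)C)c(OC)c1C1(O)OCc2cc(C)cc(OCOC)c12 | intermediate
13 | 1-{4-hydroxy-3-[2-hydroxy-6-(hydroxymethyl)-4-methylbenzoyl]-2-methoxyphenyl}-3-methylbutan-1-one | COc1c(C(=O)CC(C)C)ccc(O)c1C(=O)c1c(O)cc(C)cc1CO | intermediate
14 | 6'-(hydroxymethyl)-4-methoxy-4'-methyl-5-(3-methylbutanoyl)-3H-spiro[1-benzofuran-2,1'-cyclohexa-3',5'-diene]-2',3-dione (spirodienone, both configurations at the spiro carbon, not isolated) | COc1c(C(=O)CC(C)C)ccc2OC3(C(=O)C=C(C)C=C3CO)C(=O)c12 | intermediate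
15 | 6-[2-hydroxy-6-(hydroxymethyl)-4-methylphenoxy]-2-methoxy-3-(3-methylbutanoyl)benzoic acid | COc1c(C(=O)CC(C)C)ccc(Oc2c(O)cc(C)cc2CO)c1C(=O)O | intermediate
16 | 6-[2-hydroxy-6-(hydroxymethyl)-4-methylphenoxy]-3-[(1R)-1-hydroxy-3-methylbutyl]-2-methoxybenzoic acid | COc1c([C@H](O)CC(C)C)ccc(Oc2c(O)cc(C)cc2CO)c1C(=O)O | target

## Step count and least certain steps

Total: 10 steps. Longest linear sequence: 8 steps (steps 3 to 10, from 4). The ring A branch (steps 1 and 2) joins at step 6.

**Step 9 (key step).** Four processes could spoil it:
- dearomatization of the wrong ring, or capture of the oxidized ring B at its open para position by acetate;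
- Diels–Alder dimerization of the cyclohexa-2,4-dienone before the base arrives;
- opening of the dienone ring by hydroxide instead of loss of the acyl group;
- further oxidation of the product phenol if oxidant is still present when base is added.

The fallback gives up the rearrangement and forms the ether by a classical copper-catalysed coupling. It sets out from 10 and 7 and comes back at 15. Quenching 10 with DMF would give 3-(1-hydroxy-3-methylbutyl)-2-methoxy-6-(methoxymethoxy)benzaldehyde F1. MnO2 would oxidize its carbinol to 2-methoxy-6-(methoxymethoxy)-3-(3-methylbutanoyl)benzaldehyde F2, and aqueous HCl would free the phenol to give 6-hydroxy-2-methoxy-3-(3-methylbutanoyl)benzaldehyde F3. Quenching 7 with I2 would give [2-iodo-3-(methoxymethoxy)-5-methylphenyl]methanol F4. Ullmann coupling of F3 with F4 (CuI, picolinic acid, K3PO4, DMSO, 90 °C) would give 6-[2-(hydroxymethyl)-6-(methoxymethoxy)-4-methylphenoxy]-2-methoxy-3-(3-methylbutanoyl)benzaldehyde F5. Pinnick oxidation (NaClO2, NaH2PO4, 2-methyl-2-butene) would give 6-[2-(hydroxymethyl)-6-(methoxymethoxy)-4-methylphenoxy]-2-methoxy-3-(3-methylbutanoyl)benzoic acid F6, and aqueous HCl in THF would remove the last acetal to give 15.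

**Step 6.** The hindered aryllithium could deprotonate the benzylic O–CH2 of the lactone instead of adding to the carbonyl. Lithiation could also stray to the position that is ortho only to the acetal oxygen. The fallback lowers the oxidation level of the electrophile and defers the oxidation. It sets out from 7 and 10 and comes back at 12. Quenching 7 with DMF would give, after work-up, 7-(methoxymethoxy)-5-methyl-1,3-dihydro-2-benzofuran-1-ol F7. As its lithium salt this reacts through the open aldehyde and should add 10 to give 1-(3-{hydroxy[2-(hydroxymethyl)-6-(methoxymethoxy)-4-methylphenyl]methyl}-2-methoxy-4-(methoxymethoxy)phenyl)-3-methylbutan-1-ol F8. DDQ (2.4 equiv, wet CH2Cl2) would oxidize both electron-rich secondary carbinols and the product would close to 12.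

**Step 7.** Hydride abstraction could also occur at the O–CH2 group of the hemiketal ring, the primary alcohol of the open tautomer could be oxidized, or the oxidation could stall. The fallback carries the ketone through the coupling instead of making it afterwards. It sets out from 3 and comes back at 12. MnO2 would oxidize 3 to 1-[2-methoxy-4-(methoxymethoxy)phenyl]-3-methylbutan-1-one F9. Enolization with LiN(SiMe3)2 followed by ring lithiation with s-BuLi/TMEDA at −78 °C would give lithium 1-[3-lithio-2-methoxy-4-(methoxymethoxy)phenyl]-3-methylbut-1-en-1-olate F10. Addition of F10 to 9 and aqueous quench would give 12 directly.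

**Step 10.** Facial discrimination could be poor, or turnover slow, because the ketone is flanked by OMe and carries a β-branched alkyl group on an electron-rich ring. The fallback replaces the metal hydride by an enzyme. It sets out from 15 and comes back at 16: an (R)-selective NADPH-dependent ketoreductase, chosen from a panel, with glucose and glucose dehydrogenase for cofactor recycling in phosphate buffer (pH 7)/DMSO at 30 °C, should reduce the carboxylate of 15 to 16 without any new intermediate.

## Further compounds

F1 | step 9 | 3-(1-hydroxy-3-methylbutyl)-2-methoxy-6-(methoxymethoxy)benzaldehyde (racemic) | COCOc1ccc(C(O)CC(C)C)c(OC)c1C=O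
F2 | step 9 | 2-methoxy-6-(methoxymethoxy)-3-(3-methylbutanoyl)benzaldehyde | COCOc1ccc(C(=O)CC(C)C)c(OC)c1C=O
F3 | step 9 | 6-hydroxy-2-methoxy-3-(3-methylbutanoyl)benzaldehyde | COc1c(C(=O)CC(C)C)ccc(O)c1C=O
F4 | step 9 | [2-iodo-3-(methoxymethoxy)-5-methylphenyl]methanol | COCOc1cc(C)cc(CO)c1I
F5 | step 9 | 6-[2-(hydroxymethyl)-6-(methoxymethoxy)-4-methylphenoxy]-2-methoxy-3-(3-methylbutanoyl)benzaldehyde | COCOc1cc(C)cc(CO)c1Oc1ccc(C(=O)CC(C)C)c(OC)c1C=O
F6 | step 9 | 6-[2-(hydroxymethyl)-6-(methoxymethoxy)-4-methylphenoxy]-2-methoxy-3-(3-methylbutanoyl)benzoic acid | COCOc1cc(C)cc(CO)c1Oc1ccc(C(=O)CC(C)C)c(OC)c1C(=O)O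
F7 | step 6 | 7-(methoxymethoxy)-5-methyl-1,3-dihydro-2-benzofuran-1-ol (racemic) | COCOc1cc(C)cc2COC(O)c12
F8 | step 6 | 1-(3-{hydroxy[2-(hydroxymethyl)-6-(methoxymethoxy)-4-methylphenyl]methyl}-2-methoxy-4-(methoxymethoxy)phenyl)-3-methylbutan-1-ol (mixture of stereoisomers) | COCOc1ccc(C(O)CC(C)C)c(OC)c1C(O)c1c(OCOC)cc(C)cc1CO
F9 | step 7 | 1-[2-methoxy-4-(methoxymethoxy)phenyl]-3-methylbutan-1-one | COCOc1ccc(C(=O)CC(C)C)c(OC)c1
F10 | step 7 | lithium 1-[3-lithio-2-methoxy-4-(methoxymethoxy)phenyl]-3-methylbut-1-en-1-olate | COCOc1ccc(C(O[Li])=CC(C)C)c(OC)c1[Li]
F0 | step 10 | none | none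
A1 | alternative 1 | 2-({[tert-butyl(dimethyl)silyl]oxy}methyl)-6-(methoxymethoxy)-4-methylphenol | COCOc1cc(C)cc(CO[Si](C)(C)C(C)(C)C)c1O
A2 | alternative 1 | 2-fluoro-6-methoxybenzaldehyde | COc1cccc(F)c1C=O
A3 | alternative 1 | 2-[2-({[tert-butyl(dimethyl)silyl]oxy}methyl)-6-(methoxymethoxy)-4-methylphenoxy]-6-methoxybenzaldehyde | COCOc1cc(C)cc(CO[Si](C)(C)C(C)(C)C)c1Oc1cccc(OC)c1C=O
A4 | alternative 2 | 3-methoxy-2-(trimethylsilyl)phenyl trifluoromethanesulfonate | COc1cccc(OS(=O)(=O)C(F)(F)F)c1[Si](C)(C)C
A5 | alternative 2 | 2-[2-({[tert-butyl(dimethyl)silyl]oxy}methyl)-6-(methoxymethoxy)-4-methylphenoxy]-6-methoxybenzoic acid | COCOc1cc(C)cc(CO[Si](C)(C)C(C)(C)C)c1Oc1cccc(OC)c1C(=O)O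
A6 | alternative 3 | (E)-5-{[tert-butyl(dimethyl)silyl]oxy}-1-diazo-7-methyloct-3-en-2-one (racemic) | [N-]=[N+]=CC(=O)/C=C/C(O[Si](C)(C)C(C)(C)C)CC(C)C
A7 | alternative 3 | methyl 3-[2-({[tert-butyl(dimethyl)silyl]oxy}methyl)-6-(methoxymethoxy)-4-methylphenoxy]prop-2-ynoate | COC(=O)C#COc1c(OCOC)cc(C)cc1CO[Si](C)(C)C(C)(C)C
A8 | alternative 3 | methyl 3-(1-{[tert-butyl(dimethyl)silyl]oxy}-3-methylbutyl)-6-[2-({[tert-butyl(dimethyl)silyl]oxy}methyl)-6-(methoxymethoxy)-4-methylphenoxy]-2-hydroxybenzoate (racemic) | COC(=O)c1c(O)c(C(O[Si](C)(C)C(C)(C)C)CC(C)C)ccc1Oc1c(OCOC)cc(C)cc1CO[Si](C)(C)C(C)(C)C
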